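The numbers of this flask were set for the occasion.

Solid left over at the end of a run is what I look for first in a flask like this, because while crystals remain, the dissolved starting material has a ceiling and the enzyme works against a steady source.

the same everywhere: solid substrate 0.050 M; time 10 min
- cedar: enzyme 0.60 µM
- alder: enzyme 1.5 µM
- maple: enzyme 5.0 µM
- oak: enzyme 15 µM
- birch: enzyme 50 µM

    solid substrate ⇌ starting material, rate k1*(cs1 - [starting material]) while solid is left; crystals form when [starting material] > cs1 (cs1 = 20 mM, k1 = 0.0753 s⁻¹)
    starting material + enzyme → target + enzyme, rate k2*[starting material]*[enzyme]/(1 + ([starting material]/Km2) + ([starting material]/Ksi2)^2) (Km2 = 0.109 M, Ksi2 = 28.5 mM, k2 = 1730 L mol⁻¹ s⁻¹)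
    enzyme + target → enzyme + over-reaction product (k3 = 161 L mol⁻¹ s⁻¹)

- solid, in amounts per volume of the solution: solid substrate
- at the start none of the solid substrate is in solution
- "hardly changes" means that all values lie within two and a half points (for a concentration: within two and a half percent of the largest)
- run time (cedar): 10 min

- amount of target at the end, in percent of the solid substrate charged for cedar, alder, maple, oak, birch, in this order
- how that number moves from the first to the last of them (falls, then rises / hardly changes / rises all the way / falls all the way / rises, then falls)

The rate law of the enzyme step climbs with c(starting material) up to 28.5 mM, and the solubility of 20 mM lies below that, so the step runs fastest at saturation. There one enzyme molecule turns over 20.6 s⁻¹, which I call the top turnover. Dividing the charge by the top turnover times c(enzyme) gives a use-up time, the shortest time in which that flask can get through its charge.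

At the low end this gives a ceiling. Cedar can turn over 14.9% of its charge in the run and alder 37.2%. Little of that target is lost in cedar, since its half-life of 120 min is long against the run.

At the high end, oak has a use-up time of 2.69 min, short against the run, and the run becomes mostly decay. With the enzyme constant, target decays pseudo-first-order, with a time constant of 6.90 min. If all of it were born at the start, oak keeps 23.5%, my floor. If all of it were born at the end of the use-up time, oak keeps 34.7%, my upper mark, which is an estimate and no strict bound, as the use-up time is a shortest time and some target can be born later. A steady feed over that time lies between them, and that is my number for oak: 28.7%.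

The two ends join where the use-up time equals the run, at 4.04 µM of enzyme, so I expect a rise and then a fall.

The forecast gives 14.2%, 33.9%, 73%, 31% and 1.1%, a row that rises, then falls, and says “the yield peaks near maple and collapses by birch”. Its oak value stands inside my bracket and above my own number.

The simulation gives 14.2%, 33.9%, 72.6%, 30.3% and 1.13%, a row that rises, then falls.

At 20.6 s⁻¹, cedar's use-up time is 67.3 min against the run of 10 min, and cedar ends with 45.7% of its charge still solid, while oak shows 0% solid after 5.00 min and ends with 69.7% as over-reaction product. Maple, at 8.07 min, ends with 0% solid and 4.71% dissolved, and the row's turn reads 4.6 µM against the reckoned crossing at 4.04 µM.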